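A direct plan would build each flavan half from a salicylaldehyde and a cinnamaldehyde by iminium-catalysed oxa-Michael/aldol annulation and cut the 3-formyl group down to oxygen by Baeyer–Villiger oxidation. It would then join the upper enol formate A1 to tetra-O-benzylepicatechin A2 at C4–C8 under acid and finish by hydrogenolysis.
- Weak point 1, the acid-triggered union of A1 with A2: this hydroarylation is untested, and one protonation would have to set C3 (2,3-cis) before the arene sets C4, with hydride transfer from C2–H and oligomerisation as competing paths.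
- Weak point 2, the four-step build-up of A2 through flavan-3-one A3 and a hydride reduction: this is a redox detour to a compound that is one step from commercial (−)-epicatechin, and the C2–H of A3 is acidic.
- Weak point 3, the organocatalytic chromene annulation with electron-rich partners: the oxa-Michael step is reversible, so the ee of C2 is at risk, and the enol formate is labile on silica.

**Retrosynthetic overview** (upper unit: rings A, C, B; lower unit: rings D, F, E)
- C4 of ring C is a doubly benzylic methine between C4a of ring A (para to O7) and C8 of ring D (2,4,6-trioxygenated). Ring C is cut at C4–C4a, not at the interflavan bond: the cation at C4 is stabilised by ring D and trapped by ring A, which is tethered through O1.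
- The precursor is an open-chain carbinol made from an 8-lithiated epicatechin ether and an aldehyde. The C4–C8 bond is therefore formed first, by carbanion chemistry, at a centre whose configuration is erased on ionisation.
- C2 and C3 (cis) are set together in the open chain by a syn-alkoxyallylboration, and O1 is added by an O-arylation that retains configuration. No protonation sets C3 and no redox correction is needed.
- Ring order: ring F comes from the chiral pool (commercial epicatechin), then the interflavan bond, then ring C last.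

Key step: step 7

Assumption: the Ipc2B reagent derived from (+)-α-pinene is taken to deliver the allyl unit to the Si face of an aromatic aldehyde (the usual sense for this borane); if the opposite sense were found, the antipodal borane would be used with no other change.

**Step 1**
Reactants: 1 (−)-epicatechin
Product: 2 (2R,3R)-3,5,7-tris(benzyloxy)-2-[3,4-bis(benzyloxy)phenyl]chromane (penta-O-benzylepicatechin)
Conditions: NaH (6.5 equiv), BnBr (6.5 equiv), DMF, −20 °C → rt
Reagents that add atoms: benzyl bromide, BrCc1ccccc1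
Why: Williamson benzylation of the four phenols and the C3 alkoxide, run cold with the halide present from the start so that the phenoxides are capped before base can open ring F and epimerise C2; no stereocentre is touched.

**Step 2**
Reactants: 2 penta-O-benzylepicatechin
Product: 3 (2R,3R)-3,5,7-tris(benzyloxy)-2-[3,4-bis(benzyloxy)phenyl]-8-bromochromane
Conditions: NBS (1.05 equiv), CH2Cl2, −78 °C → rt
Reagents that add atoms: N-bromosuccinimide, O=C1CCC(=O)N1Br
Why: Electrophilic aromatic bromination, in which C8 of ring D is the more reactive of the two open positions of benzylated flavan-3-ols, gives the handle for lithiation.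

**Step 3**
Reactants: 4 allyl methoxymethyl ether; 5 4-(benzyloxy)benzaldehyde
Product: 7 (1R,2R)-1-[4-(benzyloxy)phenyl]-2-(methoxymethoxy)but-3-en-1-ol, via (Z)-alkoxyallylborane 6 (not isolated)
Conditions: 4, s-BuLi, THF, −78 °C; (−)-Ipc2BOMe; BF3·OEt2; then 5, −78 °C; NaOH, H2O2, 0 °C → rt
Reagents that add atoms: none
Why: Brown (Z)-γ-alkoxyallylboration, in which the closed Zimmerman–Traxler chair of the Z-allylborane gives the syn 1,2-diol monoether and the isopinocampheyl groups select the aldehyde face, sets C2 and C3 of the upper unit together and leaves the benzylic hydroxyl as the only free OH.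

**Step 4**
Reactants: 7 (1R,2R)-1-[4-(benzyloxy)phenyl]-2-(methoxymethoxy)but-3-en-1-ol; 8 1-(benzyloxy)-3-iodobenzene
Product: 9 1-(benzyloxy)-3-{[(1R,2R)-1-[4-(benzyloxy)phenyl]-2-(methoxymethoxy)but-3-en-1-yl]oxy}benzene
Conditions: 8 (3 equiv), CuI (20 mol%), 3,4,7,8-tetramethyl-1,10-phenanthroline (40 mol%), Cs2CO3 (2 equiv), 4 Å MS, toluene, 100 °C
Reagents that add atoms: none
Why: Copper-catalysed Ullmann-type etherification of a secondary alcohol with an aryl iodide forms only the aryl C–O bond, so the carbinol C–O bond and its configuration (future C2–O1) are retained.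

**Step 5**
Reactants: 9 1-(benzyloxy)-3-{[(1R,2R)-1-[4-(benzyloxy)phenyl]-2-(methoxymethoxy)but-3-en-1-yl]oxy}benzene
Product: 10 (2S,3R)-3-[3-(benzyloxy)phenoxy]-3-[4-(benzyloxy)phenyl]-2-(methoxymethoxy)propanal
Conditions: OsO4 (2 mol%), NaIO4 (4 equiv), 2,6-lutidine (2 equiv), dioxane–H2O (3:1), rt; used crude
Reagents that add atoms: sodium periodate, [Na+].[O-]I(=O)(=O)=O
Why: Lemieux–Johnson oxidative cleavage of the vinyl group to the aldehyde that becomes C4, buffered by lutidine so that the α-alkoxy centre does not epimerise and the β-aryloxy group is not eliminated; the change of descriptor at C2 comes from the priority rules only.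

**Step 6**
Reactants: 3 (2R,3R)-3,5,7-tris(benzyloxy)-2-[3,4-bis(benzyloxy)phenyl]-8-bromochromane; 10 (2S,3R)-3-[3-(benzyloxy)phenoxy]-3-[4-(benzyloxy)phenyl]-2-(methoxymethoxy)propanal
Product: 12 (1RS,2R,3R)-3-[3-(benzyloxy)phenoxy]-3-[4-(benzyloxy)phenyl]-2-(methoxymethoxy)-1-{(2R,3R)-3,5,7-tris(benzyloxy)-2-[3,4-bis(benzyloxy)phenyl]chroman-8-yl}propan-1-ol (both C1 epimers), via aryllithium 11 (not isolated)
Conditions: 3 (1.3 equiv), n-BuLi (1.3 equiv), THF, −78 °C, 15 min; then 10, −78 °C; pH 7 buffer; Et3N-washed silica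
Reagents that add atoms: none
Why: Bromine–lithium exchange and 1,2-addition of the 2,6-dialkoxyaryllithium to the aldehyde at −78 °C, faster than enolisation, forms the interflavan C4–C8 bond; the configuration of the new carbinol is irrelevant because step 7 ionises it.

**Step 7**
Reactants: 12 carbinol (both C1 epimers)
Product: 14 (2R,3R,4R)-7-(benzyloxy)-2-[4-(benzyloxy)phenyl]-4-{(2R,3R)-3,5,7-tris(benzyloxy)-2-[3,4-bis(benzyloxy)phenyl]chroman-8-yl}chroman-3-ol, via cyclised MOM ether 13 (not isolated)
Conditions: TMSOTf (0.2 equiv), 4 Å MS, CH2Cl2 (5 mM), −78 → −40 °C; then 2,2'-bipyridyl (3 equiv), TMSOTf (2 equiv), 0 °C → rt; H2O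
Reagents that add atoms: none
Why: Acid released from the silyl triflate ionises the C4 hydroxyl of either epimer of 12 to one planar benzylic cation stabilised by the trioxygenated ring D, and C4a of ring A attacks it in an intramolecular Friedel–Crafts alkylation; the closest known reaction types are the dehydrative cyclisation of 3-aryloxy-1-arylpropan-1-ols to 4-arylchromans and the epoxy-arene cyclisation that gives trans-4-arylchroman-3-ols. Ring C closes as a six-membered ring by C–C bond formation between the tethered arene and the cation; the five-membered alternative through ring B would use a position meta to its oxygen and is not activated. The new stereocentre C4 is controlled by C3: the cation should react through the rotamer that holds C3–H in its plane next to the ortho-disubstituted ring D (least A(1,3) strain), ring A can reach only the face on which C2 lies, and this places ring D trans to the C3 oxygen (4R); displacement with inversion of a C3 acetal oxygen bridging to C4 would give the same result. The step needs chemoselective ionisation at C4 beside the p-alkoxybenzylic C2–O1 aryl ether, which the much greater stabilisation by ring D and the low temperature should secure, and attack para to the benzyloxy group of ring A, which sterics and electronics both favour over the position between the two oxygens. In the second stage the same silyl triflate, buffered by 2,2'-bipyridyl, turns the MOM ether into a pyridinium acetal that water hydrolyses, so the acid-sensitive C4 is not exposed to protic acid.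

**Step 8**
Reactants: 14 (2R,3R,4R)-7-(benzyloxy)-2-[4-(benzyloxy)phenyl]-4-{(2R,3R)-3,5,7-tris(benzyloxy)-2-[3,4-bis(benzyloxy)phenyl]chroman-8-yl}chroman-3-ol
Product: 15 (2R,3R,4R)-2-(4-hydroxyphenyl)-4-[(2R,3R)-2-(3,4-dihydroxyphenyl)-3,5,7-trihydroxychroman-8-yl]chroman-3,7-diol (CNP0118995.2)
Conditions: H2 (1 atm), 20% Pd(OH)2/C, THF–MeOH–H2O, rt
Reagents that add atoms: none
Why: Hydrogenolysis of the seven benzyl ethers, the usual last step for benzylated proanthocyanidins, leaves the C2–O1 bonds, the bis-benzylic C4 and all five stereocentres untouched.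

**Compound list**
1 | (−)-epicatechin, (2R,3R)-2-(3,4-dihydroxyphenyl)chroman-3,5,7-triol | Oc1cc(O)c2c(c1)O[C@H](c1ccc(O)c(O)c1)[C@H](O)C2 | starting material
2 | (2R,3R)-3,5,7-tris(benzyloxy)-2-[3,4-bis(benzyloxy)phenyl]chromane | C(c1ccccc1)Oc1cc(OCc3ccccc3)c2c(c1)O[C@H](c1ccc(OCc3ccccc3)c(OCc3ccccc3)c1)[C@H](OCc1ccccc1)C2 | intermediate
3 | (2R,3R)-3,5,7-tris(benzyloxy)-2-[3,4-bis(benzyloxy)phenyl]-8-bromochromane | C(c1ccccc1)Oc1cc(OCc3ccccc3)c2c(c1Br)O[C@H](c1ccc(OCc3ccccc3)c(OCc3ccccc3)c1)[C@H](OCc1ccccc1)C2 | intermediate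
4 | allyl methoxymethyl ether, 3-(methoxymethoxy)prop-1-ene | C=CCOCOC | starting material
5 | 4-(benzyloxy)benzaldehyde | O=Cc1ccc(OCc2ccccc2)cc1 | starting material
6 | [(Z)-3-(methoxymethoxy)allyl]bis(isopinocampheyl)borane (isopinocampheyl groups from (+)-α-pinene) | COCO/C=C\CB([C@@H]1C[C@@H]2C[C@H]([C@H]1C)C2(C)C)[C@@H]1C[C@@H]2C[C@H]([C@H]1C)C2(C)C | intermediate (not isolated)
7 | (1R,2R)-1-[4-(benzyloxy)phenyl]-2-(methoxymethoxy)but-3-en-1-ol | O[C@H](c1ccc(OCc2ccccc2)cc1)[C@H](OCOC)C=C | intermediate
8 | 1-(benzyloxy)-3-iodobenzene | Ic1cccc(OCc2ccccc2)c1 | starting material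
9 | 1-(benzyloxy)-3-{[(1R,2R)-1-[4-(benzyloxy)phenyl]-2-(methoxymethoxy)but-3-en-1-yl]oxy}benzene | C(c1ccccc1)Oc1cccc(c1)O[C@H](c1ccc(OCc2ccccc2)cc1)[C@H](OCOC)C=C | intermediate
10 | (2S,3R)-3-[3-(benzyloxy)phenoxy]-3-[4-(benzyloxy)phenyl]-2-(methoxymethoxy)propanal | C(c1ccccc1)Oc1cccc(c1)O[C@H](c1ccc(OCc2ccccc2)cc1)[C@H](OCOC)C=O | intermediate
11 | {(2R,3R)-3,5,7-tris(benzyloxy)-2-[3,4-bis(benzyloxy)phenyl]chroman-8-yl}lithium | [Li]c1c(OCc2ccccc2)cc(OCc2ccccc2)c2c1O[C@H](c1ccc(OCc3ccccc3)c(OCc3ccccc3)c1)[C@H](OCc1ccccc1)C2 | intermediate (not isolated)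
12 | (1RS,2R,3R)-3-[3-(benzyloxy)phenoxy]-3-[4-(benzyloxy)phenyl]-2-(methoxymethoxy)-1-{(2R,3R)-3,5,7-tris(benzyloxy)-2-[3,4-bis(benzyloxy)phenyl]chroman-8-yl}propan-1-ol | C(c1ccccc1)Oc1cccc(c1)O[C@H](c1ccc(OCc2ccccc2)cc1)[C@H](OCOC)C(O)c1c(OCc2ccccc2)cc(OCc2ccccc2)c2c1O[C@H](c1ccc(OCc3ccccc3)c(OCc3ccccc3)c1)[C@H](OCc1ccccc1)C2 | intermediate
13 | (2R,3R,4R)-7-(benzyloxy)-2-[4-(benzyloxy)phenyl]-3-(methoxymethoxy)-4-{(2R,3R)-3,5,7-tris(benzyloxy)-2-[3,4-bis(benzyloxy)phenyl]chroman-8-yl}chromane | C(c1ccccc1)Oc1ccc([C@H]2Oc3cc(OCc5ccccc5)ccc3[C@H](c3c(OCc5ccccc5)cc(OCc5ccccc5)c4c3O[C@H](c3ccc(OCc5ccccc5)c(OCc5ccccc5)c3)[C@H](OCc3ccccc3)C4)[C@H]2OCOC)cc1 | intermediate (not isolated)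
14 | (2R,3R,4R)-7-(benzyloxy)-2-[4-(benzyloxy)phenyl]-4-{(2R,3R)-3,5,7-tris(benzyloxy)-2-[3,4-bis(benzyloxy)phenyl]chroman-8-yl}chroman-3-ol | C(c1ccccc1)Oc1ccc([C@H]2Oc3cc(OCc5ccccc5)ccc3[C@H](c3c(OCc5ccccc5)cc(OCc5ccccc5)c4c3O[C@H](c3ccc(OCc5ccccc5)c(OCc5ccccc5)c3)[C@H](OCc3ccccc3)C4)[C@H]2O)cc1 | intermediate
15 | (2R,3R,4R)-2-(4-hydroxyphenyl)-4-[(2R,3R)-2-(3,4-dihydroxyphenyl)-3,5,7-trihydroxychroman-8-yl]chroman-3,7-diol | Oc1ccc([C@H]2Oc3cc(O)ccc3[C@H](c3c(O)cc(O)c4c3O[C@H](c3ccc(O)c(O)c3)[C@H](O)C4)[C@H]2O)cc1 | target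

**Totals**
Total step count: 8. Longest linear sequence: 6 (steps 3 to 8).

**Steps most likely to fail**

1. Step 7. The ring-D-stabilised cation may lose H3 to an enol ether or be captured with poor facial selectivity, or the C2–O1 benzylic aryl ether may ionise. Fallback: the order of the two arylations of C4 would be reversed with established chemistry. Aldehyde 10 would be cyclised by intramolecular carbonyl–arene hydroxyalkylation (BF3·OEt2 or Me2AlCl, CH2Cl2, −78 °C) to (2R,3R)-7-(benzyloxy)-2-[4-(benzyloxy)phenyl]-3-(methoxymethoxy)chroman-4-ol F1. F1 would then be ionised (TMSOTf, −78 °C) in the presence of 2, whose C8 should attack the flavan-4-yl cation trans to the 3-oxygen, as is usual for 2,3-cis units. This sets out from 10 and 2 and comes back to the route at 13, which the second stage of step 7 would convert to 14.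

2. Step 4. The hindered benzylic alkoxide may couple slowly on copper, or be oxidised to the ketone. Fallback: the aryl group would be transferred without a transition metal from a hypervalent (trivalent) iodine reagent. Iodide 8 would be oxidised (mCPBA, TsOH·H2O, MeCN) and condensed with 1,3,5-trimethoxybenzene to [3-(benzyloxy)phenyl](2,4,6-trimethoxyphenyl)iodonium 4-methylbenzenesulfonate F2. The sodium alkoxide of 7 (NaH, toluene, rt) would then take the less electron-rich aryl group from F2 by ligand coupling, again with retention at carbon. This sets out from 7 and 8 and comes back at 9.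

3. Step 6. The basic aryllithium may enolise the aldehyde and eliminate the β-aryloxy group instead of adding. Fallback: a non-basic Nozaki–Hiyama–Kishi coupling. Compound 2 would be iodinated with N-iodosuccinimide to (2R,3R)-3,5,7-tris(benzyloxy)-2-[3,4-bis(benzyloxy)phenyl]-8-iodochromane F3, and F3 would be coupled with 10 (CrCl2, NiCl2 (2 mol%), DMF–THF, rt). The aryl chromium species, formed from divalent chromium under nickel catalysis, adds to aldehydes without enolisation. This sets out from 2 and 10 and comes back at 12.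

**Further compounds**
F1 | step 7 | (2R,3R)-7-(benzyloxy)-2-[4-(benzyloxy)phenyl]-3-(methoxymethoxy)chroman-4-ol (C4 epimers) | C(c1ccccc1)Oc1ccc([C@H]2Oc3cc(OCc5ccccc5)ccc3C(O)[C@H]2OCOC)cc1
F2 | step 4 | [3-(benzyloxy)phenyl](2,4,6-trimethoxyphenyl)iodonium 4-methylbenzenesulfonate | COc1cc(OC)c([I+]c2cccc(OCc3ccccc3)c2)c(OC)c1.Cc1ccc(cc1)S([O-])(=O)=O
F3 | step 6 | (2R,3R)-3,5,7-tris(benzyloxy)-2-[3,4-bis(benzyloxy)phenyl]-8-iodochromane | C(c1ccccc1)Oc1cc(OCc3ccccc3)c2c(c1I)O[C@H](c1ccc(OCc3ccccc3)c(OCc3ccccc3)c1)[C@H](OCc1ccccc1)C2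
A1 | direct plan | (2R)-7-(benzyloxy)-2-[4-(benzyloxy)phenyl]-2H-chromen-3-yl formate | C(c1ccccc1)Oc1ccc([C@H]2Oc3cc(OCc4ccccc4)ccc3C=C2OC=O)cc1
A2 | direct plan | (2R,3R)-5,7-bis(benzyloxy)-2-[3,4-bis(benzyloxy)phenyl]chroman-3-ol | C(c1ccccc1)Oc1cc(OCc3ccccc3)c2c(c1)O[C@H](c1ccc(OCc3ccccc3)c(OCc3ccccc3)c1)[C@H](O)C2
A3 | direct plan | (2R)-5,7-bis(benzyloxy)-2-[3,4-bis(benzyloxy)phenyl]chroman-3-one | C(c1ccccc1)Oc1cc(OCc3ccccc3)c2c(c1)O[C@H](c1ccc(OCc3ccccc3)c(OCc3ccccc3)c1)C(=O)C2
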